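**Strategy.** Rings C and E each carry five adjacent oxygenated carbons and one C–H. Ring E (C1 bonded to the ring D ether oxygen, C2 to the ring F ether oxygen, C3–C5 hydroxylated, C6–H) is disconnected to a squarate, which supplies C1–C4 with their oxygens, and a 1-ethoxyvinyl group, which supplies C5 and C6. Thermolysis of cyclobutenone 9, a 2-aryloxy-3,4-dimethoxy-4-(1-ethoxyvinyl)cyclobutenone already bearing ring F, opens it to a dienylketene that closes the C1–C6 bond and delivers ring E with a single free hydroxyl at C1. Ether coupling and Dakin oxidation add ring D; the cycle is repeated for ring C, then rings B and A follow, and BBr3 frees all hydroxyls.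

Key step: step 6

Remarks on the chemistry:
- The target is achiral. Compounds 8, 9, 18 and 19 each carry one quaternary stereocentre, are made and used as racemates, and lose that centre in the thermolysis.
- Ring C is numbered like ring E: C1 bonded to the ring B ether oxygen, C2 to the ring D ether oxygen, C6–H.
- The mixed squarates are made from the preformed chloro methoxy squarate 3, so the phenol enters last and displaces chloride, not methoxide.
- 1-Ethoxyvinyllithium 7 is made in a step of its own (step 4) and used as a THF solution. The solution does not keep, so step 4 is run immediately before each of the two additions (steps 5 and 10).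
- The tertiary alkoxide is methylated in the same flask, so the acid-sensitive carbinol is never handled.
- Shorthand: ArDEF, ArCDEF and ArBCDEF are the aryl residues of phenols 16, 22 and 25 (the phenol minus OH).
- Assumption: 2-hydroxy-3,4-dimethoxybenzaldehyde, (3,4,5-trimethoxyphenyl)boronic acid and 4-fluoro-3,5-dimethoxybenzaldehyde, used only in fallbacks, are taken to be purchasable.

**Route**

Step 1
Reactants: 1 squaric acid
Product: 2 squaryl dichloride (3,4-dichlorocyclobut-3-ene-1,2-dione)
Conditions: (COCl)2, DMF (cat.), CH2Cl2, reflux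
Reagents that add atoms: oxalyl chloride, ClC(=O)C(=O)Cl
Why: Vilsmeier-type activation by the chloroiminium salt formed from DMF and oxalyl chloride should turn both vinylogous acid hydroxyls into chlorides, as in ordinary acid chloride formation.

Step 2
Reactants: 2 squaryl dichloride
Product: 3 3-chloro-4-methoxycyclobut-3-ene-1,2-dione
Conditions: MeOH (1.0 equiv), Et2O, 0 °C → rt
Reagents that add atoms: methanol, CO
Why: Vinylogous acyl substitution (addition–elimination) by one equivalent of methanol should stop at the monoester, because the methoxy group donates into the dione and deactivates the remaining chloride.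

Step 3
Reactants: 3 3-chloro-4-methoxycyclobut-3-ene-1,2-dione; 4 3,4,5-trimethoxyphenol
Product: 5 3-methoxy-4-(3,4,5-trimethoxyphenoxy)cyclobut-3-ene-1,2-dione
Conditions: i-Pr2NEt, CH2Cl2, −78 → 0 °C
Reagents that add atoms: none
Why: Addition–elimination of the phenol oxygen at the chloride-bearing carbon (vinylogous acyl substitution) should give the mixed squarate, since chloride leaves far more readily than methoxide and O-attack is the kinetic path with a hindered amine at low temperature.

Step 4
Reactants: 6 ethyl vinyl ether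
Product: 7 1-ethoxyvinyllithium (THF solution, used at once)
Conditions: t-BuLi, THF, −78 → 0 °C
Reagents that add atoms: tert-butyllithium, [Li]C(C)(C)C
Why: Oxygen-assisted α-lithiation (deprotonation of the vinylic C–H next to the ether oxygen) should give the α-alkoxyvinyllithium, the standard preparation of this acyl anion equivalent.

Step 5
Reactants: 5 3-methoxy-4-(3,4,5-trimethoxyphenoxy)cyclobut-3-ene-1,2-dione; 7 1-ethoxyvinyllithium
Product: 9 racemic 4-(1-ethoxyvinyl)-3,4-dimethoxy-2-(3,4,5-trimethoxyphenoxy)cyclobut-2-en-1-one, via lithium alkoxide 8 (not isolated)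
Conditions: 7 (THF solution from step 4) added to 5, THF, −78 °C; then MeOTf, −78 → 0 °C
Reagents that add atoms: methyl trifluoromethanesulfonate, COS(=O)(=O)C(F)(F)F
Why: 1,2-Addition of the α-lithiated vinyl ether to a squarate carbonyl followed by O-methylation of the lithium alkoxide should occur at the carbonyl next to the methoxy-bearing carbon, which is conjugated with the weaker aryloxy donor and lies away from the bulky aryl group, and the new quaternary centre forms as a racemate because the substrate is achiral.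

Step 6
Reactants: 9 racemic 4-(1-ethoxyvinyl)-3,4-dimethoxy-2-(3,4,5-trimethoxyphenoxy)cyclobut-2-en-1-one
Product: 12 5-ethoxy-3,4-dimethoxy-2-(3,4,5-trimethoxyphenoxy)phenol, via dienylketene 10 (not isolated), via cyclohexadienone 11 (not isolated)
Conditions: toluene (degassed, base-washed glassware), 110 °C, Ar
Reagents that add atoms: none
Why: Heating should cleave the C1–C4 bond of the cyclobutenone by a conrotatory four-electron electrocyclic opening in which the 4-methoxy donor turns outward, so the ethoxyvinyl group ends cis to the ketene in 10. The ketene carbon then bonds to the vinyl CH2 terminus in a thermally allowed disrotatory six-electron electrocyclisation, which closes ring E as dienone 11 and is followed by irreversible enolisation to phenol 12. This is the Moore rearrangement of squarate-derived 4-alkenyl-4-alkoxycyclobutenones to hydroquinone monoethers, here applied to a substrate that differs only in its aryloxy substituent. No stereocentre is formed and the quaternary centre of racemic 9 is destroyed. The step needs torquoselectivity, secured by the outward preference of the 4-methoxy group, and clean intramolecular capture of the ketene, secured by the six-centre closure being much faster than attack on the remote aryloxy ring or on outside nucleophiles in dry, acid-free solvent. The order OH, OAr, OMe, OMe, OEt, H around ring E is fixed entirely by the connectivity of 9.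

Step 7
Reactants: 12 5-ethoxy-3,4-dimethoxy-2-(3,4,5-trimethoxyphenoxy)phenol; 13 4-bromo-3,5-dimethoxybenzaldehyde
Product: 14 4-[5-ethoxy-3,4-dimethoxy-2-(3,4,5-trimethoxyphenoxy)phenoxy]-3,5-dimethoxybenzaldehyde
Conditions: CuI (cat.), picolinic acid (cat.), K3PO4, DMSO, 90 °C
Reagents that add atoms: none
Why: Ullmann-type copper-catalysed C–O coupling of a phenol with an aryl bromide activated by its para-formyl group should form the diaryl ether, picolinic acid being a ligand suited to ortho-substituted partners.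

Step 8
Reactants: 14 4-[5-ethoxy-3,4-dimethoxy-2-(3,4,5-trimethoxyphenoxy)phenoxy]-3,5-dimethoxybenzaldehyde
Product: 16 4-[5-ethoxy-3,4-dimethoxy-2-(3,4,5-trimethoxyphenoxy)phenoxy]-3,5-dimethoxyphenol, via aryl formate 15 (not isolated)
Conditions: mCPBA, CH2Cl2, 0 °C → rt; then K2CO3 (cat.), MeOH, rt
Reagents that add atoms: 3-chloroperoxybenzoic acid, OOC(=O)c1cccc(Cl)c1
Why: Dakin oxidation, in which the electron-rich para-aryloxy ring migrates in Baeyer–Villiger fashion, should give the aryl formate, which mild methanolysis cleaves to the ring D phenol.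

Step 9
Reactants: 16 4-[5-ethoxy-3,4-dimethoxy-2-(3,4,5-trimethoxyphenoxy)phenoxy]-3,5-dimethoxyphenol; 3 3-chloro-4-methoxycyclobut-3-ene-1,2-dione
Product: 17 3-methoxy-4-(ArDEF-oxy)cyclobut-3-ene-1,2-dione
Conditions: i-Pr2NEt, CH2Cl2, −78 → 0 °C
Reagents that add atoms: none
Why: The same vinylogous acyl substitution as in step 3 should apply, the phenol of 16 being unhindered (both ortho positions are C–H).

Step 10
Reactants: 17 3-methoxy-4-(ArDEF-oxy)cyclobut-3-ene-1,2-dione; 7 1-ethoxyvinyllithium
Product: 19 racemic 4-(1-ethoxyvinyl)-3,4-dimethoxy-2-(ArDEF-oxy)cyclobut-2-en-1-one, via lithium alkoxide 18 (not isolated)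
Conditions: 7 (fresh THF solution from step 4) added to 17, THF, −78 °C; then MeOTf, −78 → 0 °C
Reagents that add atoms: methyl trifluoromethanesulfonate, COS(=O)(=O)C(F)(F)F
Why: As in step 5, 1,2-addition should take place at the carbonyl conjugated with the aryloxy group and remote from it, followed by O-methylation of the alkoxide, and the quaternary centre forms as a racemate.

Step 11
Reactants: 19 racemic 4-(1-ethoxyvinyl)-3,4-dimethoxy-2-(ArDEF-oxy)cyclobut-2-en-1-one
Product: 22 5-ethoxy-3,4-dimethoxy-2-(ArDEF-oxy)phenol (tetramer; ring C hydroxyl free), via dienylketene 20 (not isolated), via cyclohexadienone 21 (not isolated)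
Conditions: toluene (degassed, base-washed glassware), 110 °C, Ar
Reagents that add atoms: none
Why: A second Moore rearrangement (four-electron ring opening, six-electron closure, enolisation) should build ring C exactly as step 6 builds ring E, with no stereocentre formed.

Step 12
Reactants: 22 5-ethoxy-3,4-dimethoxy-2-(ArDEF-oxy)phenol; 13 4-bromo-3,5-dimethoxybenzaldehyde
Product: 23 4-(ArCDEF-oxy)-3,5-dimethoxybenzaldehyde
Conditions: CuI (cat.), picolinic acid (cat.), K3PO4, DMSO, 90 °C
Reagents that add atoms: none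
Why: The Ullmann-type coupling of step 7 should apply unchanged, because the reacting hydroxyl has the same local environment as that of phenol 12.

Step 13
Reactants: 23 4-(ArCDEF-oxy)-3,5-dimethoxybenzaldehyde
Product: 25 4-(ArCDEF-oxy)-3,5-dimethoxyphenol (pentamer; ring B hydroxyl free), via aryl formate 24 (not isolated)
Conditions: mCPBA, CH2Cl2, 0 °C → rt; then K2CO3 (cat.), MeOH, rt
Reagents that add atoms: 3-chloroperoxybenzoic acid, OOC(=O)c1cccc(Cl)c1
Why: Dakin oxidation as in step 8 should convert the formyl group into the ring B hydroxyl.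

Step 14
Reactants: 25 4-(ArCDEF-oxy)-3,5-dimethoxyphenol; 13 4-bromo-3,5-dimethoxybenzaldehyde
Product: 26 4-(ArBCDEF-oxy)-3,5-dimethoxybenzaldehyde
Conditions: CuI (cat.), picolinic acid (cat.), K3PO4, DMSO, 90 °C
Reagents that add atoms: none
Why: Ullmann-type coupling should be easier here than in steps 7 and 12, since the phenol of 25 has no ortho substituent.

Step 15
Reactants: 26 4-(ArBCDEF-oxy)-3,5-dimethoxybenzaldehyde
Product: 28 4-(ArBCDEF-oxy)-3,5-dimethoxyphenol (protected hexamer; ring A 4-hydroxyl free), via aryl formate 27 (not isolated)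
Conditions: mCPBA, CH2Cl2, 0 °C → rt; then K2CO3 (cat.), MeOH, rt
Reagents that add atoms: 3-chloroperoxybenzoic acid, OOC(=O)c1cccc(Cl)c1
Why: Dakin oxidation should place the third oxygen of ring A para to the ether link, completing the 2,4,6-trioxygenated pattern.

Step 16
Reactants: 28 4-(ArBCDEF-oxy)-3,5-dimethoxyphenol
Product: 29 target hexamer CNP0114537.0
Conditions: BBr3 (excess), CH2Cl2, −78 °C → rt; then H2O, 0 °C, Ar
Reagents that add atoms: none
Why: Lewis acid ether cleavage with BBr3 should remove all thirteen methyl and both ethyl groups by bromide attack on the alkyl carbon, while the diaryl ether bonds, which offer no such carbon, stay intact.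

**Compound list**

1 | squaric acid | OC1=C(O)C(=O)C1=O | starting material
2 | squaryl dichloride (3,4-dichlorocyclobut-3-ene-1,2-dione) | ClC1=C(Cl)C(=O)C1=O | intermediate
3 | 3-chloro-4-methoxycyclobut-3-ene-1,2-dione | COC1=C(Cl)C(=O)C1=O | intermediate
4 | 3,4,5-trimethoxyphenol | COc1cc(O)cc(OC)c1OC | starting material
5 | 3-methoxy-4-(3,4,5-trimethoxyphenoxy)cyclobut-3-ene-1,2-dione | COC1=C(Oc2cc(OC)c(OC)c(OC)c2)C(=O)C1=O | intermediate
6 | ethyl vinyl ether | C=COCC | starting material
7 | 1-ethoxyvinyllithium (THF solution) | [Li]C(=C)OCC | intermediate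
8 | racemic lithium 1-(1-ethoxyvinyl)-2-methoxy-4-oxo-3-(3,4,5-trimethoxyphenoxy)cyclobut-2-en-1-olate | O=C1C(Oc2cc(OC)c(OC)c(OC)c2)=C(OC)C1(O[Li])C(=C)OCC | intermediate (not isolated)
9 | racemic 4-(1-ethoxyvinyl)-3,4-dimethoxy-2-(3,4,5-trimethoxyphenoxy)cyclobut-2-en-1-one | O=C1C(Oc2cc(OC)c(OC)c(OC)c2)=C(OC)C1(OC)C(=C)OCC | intermediate
10 | (3Z)-5-ethoxy-3,4-dimethoxy-2-(3,4,5-trimethoxyphenoxy)hexa-1,3,5-trien-1-one (dienylketene, ketenyl and ethoxyvinyl cis) | O=C=C(Oc1cc(OC)c(OC)c(OC)c1)/C(OC)=C(OC)\C(=C)OCC | intermediate (not isolated)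
11 | 5-ethoxy-3,4-dimethoxy-2-(3,4,5-trimethoxyphenoxy)cyclohexa-2,4-dien-1-one | O=C1CC(OCC)=C(OC)C(OC)=C1Oc1cc(OC)c(OC)c(OC)c1 | intermediate (not isolated)
12 | 5-ethoxy-3,4-dimethoxy-2-(3,4,5-trimethoxyphenoxy)phenol | Oc1cc(OCC)c(OC)c(OC)c1Oc1cc(OC)c(OC)c(OC)c1 | intermediate
13 | 4-bromo-3,5-dimethoxybenzaldehyde | COc1cc(C=O)cc(OC)c1Br | starting material
14 | 4-[5-ethoxy-3,4-dimethoxy-2-(3,4,5-trimethoxyphenoxy)phenoxy]-3,5-dimethoxybenzaldehyde | O=Cc1cc(OC)c(Oc2cc(OCC)c(OC)c(OC)c2Oc2cc(OC)c(OC)c(OC)c2)c(OC)c1 | intermediate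
15 | formate ester of phenol 16 | O=COc1cc(OC)c(Oc2cc(OCC)c(OC)c(OC)c2Oc2cc(OC)c(OC)c(OC)c2)c(OC)c1 | intermediate (not isolated)
16 | 4-[5-ethoxy-3,4-dimethoxy-2-(3,4,5-trimethoxyphenoxy)phenoxy]-3,5-dimethoxyphenol | Oc1cc(OC)c(Oc2cc(OCC)c(OC)c(OC)c2Oc2cc(OC)c(OC)c(OC)c2)c(OC)c1 | intermediate
17 | 3-methoxy-4-(ArDEF-oxy)cyclobut-3-ene-1,2-dione | COC1=C(Oc2cc(OC)c(Oc3cc(OCC)c(OC)c(OC)c3Oc3cc(OC)c(OC)c(OC)c3)c(OC)c2)C(=O)C1=O | intermediate
18 | racemic lithium alkoxide from 17 and 7 | O=C1C(Oc2cc(OC)c(Oc3cc(OCC)c(OC)c(OC)c3Oc3cc(OC)c(OC)c(OC)c3)c(OC)c2)=C(OC)C1(O[Li])C(=C)OCC | intermediate (not isolated)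
19 | racemic 4-(1-ethoxyvinyl)-3,4-dimethoxy-2-(ArDEF-oxy)cyclobut-2-en-1-one | O=C1C(Oc2cc(OC)c(Oc3cc(OCC)c(OC)c(OC)c3Oc3cc(OC)c(OC)c(OC)c3)c(OC)c2)=C(OC)C1(OC)C(=C)OCC | intermediate
20 | (3Z)-5-ethoxy-3,4-dimethoxy-2-(ArDEF-oxy)hexa-1,3,5-trien-1-one (dienylketene) | O=C=C(Oc1cc(OC)c(Oc2cc(OCC)c(OC)c(OC)c2Oc2cc(OC)c(OC)c(OC)c2)c(OC)c1)/C(OC)=C(OC)\C(=C)OCC | intermediate (not isolated)
21 | 5-ethoxy-3,4-dimethoxy-2-(ArDEF-oxy)cyclohexa-2,4-dien-1-one | O=C1CC(OCC)=C(OC)C(OC)=C1Oc1cc(OC)c(Oc2cc(OCC)c(OC)c(OC)c2Oc2cc(OC)c(OC)c(OC)c2)c(OC)c1 | intermediate (not isolated)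
22 | 5-ethoxy-3,4-dimethoxy-2-(ArDEF-oxy)phenol (tetramer; ring C hydroxyl free) | Oc1cc(OCC)c(OC)c(OC)c1Oc1cc(OC)c(Oc2cc(OCC)c(OC)c(OC)c2Oc2cc(OC)c(OC)c(OC)c2)c(OC)c1 | intermediate
23 | 4-(ArCDEF-oxy)-3,5-dimethoxybenzaldehyde | O=Cc1cc(OC)c(Oc2cc(OCC)c(OC)c(OC)c2Oc2cc(OC)c(Oc3cc(OCC)c(OC)c(OC)c3Oc3cc(OC)c(OC)c(OC)c3)c(OC)c2)c(OC)c1 | intermediate
24 | formate ester of phenol 25 | O=COc1cc(OC)c(Oc2cc(OCC)c(OC)c(OC)c2Oc2cc(OC)c(Oc3cc(OCC)c(OC)c(OC)c3Oc3cc(OC)c(OC)c(OC)c3)c(OC)c2)c(OC)c1 | intermediate (not isolated)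
25 | 4-(ArCDEF-oxy)-3,5-dimethoxyphenol (pentamer; ring B hydroxyl free) | Oc1cc(OC)c(Oc2cc(OCC)c(OC)c(OC)c2Oc2cc(OC)c(Oc3cc(OCC)c(OC)c(OC)c3Oc3cc(OC)c(OC)c(OC)c3)c(OC)c2)c(OC)c1 | intermediate
26 | 4-(ArBCDEF-oxy)-3,5-dimethoxybenzaldehyde | O=Cc1cc(OC)c(Oc2cc(OC)c(Oc3cc(OCC)c(OC)c(OC)c3Oc3cc(OC)c(Oc4cc(OCC)c(OC)c(OC)c4Oc4cc(OC)c(OC)c(OC)c4)c(OC)c3)c(OC)c2)c(OC)c1 | intermediate
27 | formate ester of phenol 28 | O=COc1cc(OC)c(Oc2cc(OC)c(Oc3cc(OCC)c(OC)c(OC)c3Oc3cc(OC)c(Oc4cc(OCC)c(OC)c(OC)c4Oc4cc(OC)c(OC)c(OC)c4)c(OC)c3)c(OC)c2)c(OC)c1 | intermediate (not isolated)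
28 | 4-(ArBCDEF-oxy)-3,5-dimethoxyphenol (hexamer; thirteen OMe, two OEt, ring A 4-OH free) | Oc1cc(OC)c(Oc2cc(OC)c(Oc3cc(OCC)c(OC)c(OC)c3Oc3cc(OC)c(Oc4cc(OCC)c(OC)c(OC)c4Oc4cc(OC)c(OC)c(OC)c4)c(OC)c3)c(OC)c2)c(OC)c1 | intermediate
29 | CNP0114537.0 (hexameric phlorotannin, sixteen free hydroxyls) | Oc1cc(O)c(Oc2cc(O)c(Oc3cc(O)c(O)c(O)c3Oc3cc(O)c(Oc4cc(O)c(O)c(O)c4Oc4cc(O)c(O)c(O)c4)c(O)c3)c(O)c2)c(O)c1 | target

**Totals**

Total step count: 16 (step 4 is carried out before each of steps 5 and 10 and is counted once). Longest linear sequence: 15 steps (1 → 29 through steps 1–3 and 5–16). Step 4 is a one-step side branch from 6, and compounds 4 and 13 enter as purchased materials.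

**Three steps most likely to fail**

1. Step 6 (the thermolysis; step 11 repeats it). The ethoxyvinyl group may be protonated or hydrolysed by trace acid before the ring opens, the ketene may be diverted by adventitious nucleophiles, or the electron-rich phenol may oxidise during heating. The fallback builds ring E by classical arene chemistry. It consumes no numbered compound of the route: it sets out from purchased 2-hydroxy-3,4-dimethoxybenzaldehyde and comes back to the route at 12. Bromination (NBS, MeCN, 0 °C) at the position para to the hydroxyl, to which the hydroxyl, the 4-methoxy group and the formyl group all direct, should give 5-bromo-2-hydroxy-3,4-dimethoxybenzaldehyde F1. Copper-catalysed ethoxylation (NaOEt, CuBr, EtOH–DMF, 100 °C) should then give 5-ethoxy-2-hydroxy-3,4-dimethoxybenzaldehyde F2. Chan–Lam coupling with (3,4,5-trimethoxyphenyl)boronic acid (Cu(OAc)2 (cat.), pyridine, 4 Å molecular sieves, CH2Cl2, O2, rt), a method that tolerates doubly ortho-substituted phenols, should give 5-ethoxy-3,4-dimethoxy-2-(3,4,5-trimethoxyphenoxy)benzaldehyde F3. Dakin oxidation (mCPBA, then K2CO3/MeOH) through 5-ethoxy-3,4-dimethoxy-2-(3,4,5-trimethoxyphenoxy)phenyl formate F4 should then give 12.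

2. Step 5 (vinyllithium addition with in-flask methylation; step 10 repeats it). The two carbonyl groups may not be discriminated well enough, which would transpose aryloxy and methoxy in ring E. The organolithium may also add in conjugate fashion and expel aryloxide, or the hindered alkoxide may methylate incompletely. The fallback removes the site question by symmetry. It sets out from 2 and 4 and comes back at 9. Two equivalents of 4 with 2 (i-Pr2NEt, CH2Cl2, −78 → 0 °C) should give 3,4-bis(3,4,5-trimethoxyphenoxy)cyclobut-3-ene-1,2-dione F5, whose carbonyls are equivalent. Addition of 7 at −78 °C gives racemic lithium 1-(1-ethoxyvinyl)-4-oxo-2,3-bis(3,4,5-trimethoxyphenoxy)cyclobut-2-en-1-olate F6, and MeOTf should give racemic 4-(1-ethoxyvinyl)-4-methoxy-2,3-bis(3,4,5-trimethoxyphenoxy)cyclobut-2-en-1-one F7. In F7 only the aryloxy group at C3 sits at the β-carbon of the enone. One equivalent of NaOMe (MeOH–THF, −40 → 0 °C) should therefore exchange it for methoxy by conjugate addition–elimination (vinylogous transesterification), leave the C2 aryloxy group untouched, give 9, and return one equivalent of 4.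

3. Step 7 (hindered diaryl ether formation; steps 12 and 14 repeat it). Bond formation at a carbon flanked by two methoxy groups may be slow, so that protodebromination of 13 or degradation of the aldehyde on long heating takes over. The fallback replaces copper catalysis by uncatalysed addition–elimination on a fluoroarene, where attack at the C–F carbon is much less sensitive to the flanking groups. It sets out from 12 and comes back at 14: 12 and 4-fluoro-3,5-dimethoxybenzaldehyde (Cs2CO3, DMSO, 120 °C) should give 14 directly, so the fallback makes no new compound (F0).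

**Further compounds**

F1 | step 6 | 5-bromo-2-hydroxy-3,4-dimethoxybenzaldehyde | O=Cc1cc(Br)c(OC)c(OC)c1O
F2 | step 6 | 5-ethoxy-2-hydroxy-3,4-dimethoxybenzaldehyde | O=Cc1cc(OCC)c(OC)c(OC)c1O
F3 | step 6 | 5-ethoxy-3,4-dimethoxy-2-(3,4,5-trimethoxyphenoxy)benzaldehyde | O=Cc1cc(OCC)c(OC)c(OC)c1Oc1cc(OC)c(OC)c(OC)c1
F4 | step 6 | 5-ethoxy-3,4-dimethoxy-2-(3,4,5-trimethoxyphenoxy)phenyl formate | O=COc1cc(OCC)c(OC)c(OC)c1Oc1cc(OC)c(OC)c(OC)c1
F5 | step 5 | 3,4-bis(3,4,5-trimethoxyphenoxy)cyclobut-3-ene-1,2-dione | O=C1C(=O)C(Oc2cc(OC)c(OC)c(OC)c2)=C1Oc1cc(OC)c(OC)c(OC)c1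
F6 | step 5 | racemic lithium 1-(1-ethoxyvinyl)-4-oxo-2,3-bis(3,4,5-trimethoxyphenoxy)cyclobut-2-en-1-olate | O=C1C(Oc2cc(OC)c(OC)c(OC)c2)=C(Oc2cc(OC)c(OC)c(OC)c2)C1(O[Li])C(=C)OCC
F7 | step 5 | racemic 4-(1-ethoxyvinyl)-4-methoxy-2,3-bis(3,4,5-trimethoxyphenoxy)cyclobut-2-en-1-one | O=C1C(Oc2cc(OC)c(OC)c(OC)c2)=C(Oc2cc(OC)c(OC)c(OC)c2)C1(OC)C(=C)OCC
F0 | step 7 | none | none
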